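In the north-west run, left-handed substrate reads 36.0% and 37.1% at the last two times, so it holds level while much of it remains. Taking the two hands as equal by then, the sum of a run's last two readings of left-handed substrate is the surviving fraction of the whole substrate: 73.1% there and 75.7% in the west run, which agree within the scatter.

the same everywhere: partner 1.04 M

|  | left-handed substrate | right-handed substrate | remark | time |
|---|---|---|---|---|
| north-west | 0.13 M | 0.13 M | run made earlier |  |
| west | 0.20 M | 0.20 M | run made earlier |  |
| flask | 0.26 M | 0.26 M |  | 15 d |

| run | time / d | left-handed product / % | left-handed substrate / % |
|---|---|---|---|
| north-west | 0.167 | 22.1 | 32.6 |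
| north-west | 0.625 | 19.5 | 36.5 |
| north-west | 1.67 | 16.8 | 37.2 |
| north-west | 6.00 | 12.7 | 36.0 |
| north-west | 20.0 | 13.9 | 37.1 |
| west | 0.167 | 21.4 | 29.8 |
| west | 0.625 | 20.9 | 37.9 |
| west | 1.67 | 18.7 | 37.8 |
| west | 6.00 | 13.3 | 38.7 |
| west | 20.0 | 11.4 | 37.0 |

(readings scatter by 1 percentage point)

- partner is single-handed; left-handed substrate and right-handed substrate are mirror images of each other, charged as a racemate, each of them at the stated concentration
- the handed part of partner does not stay in what it makes, so the products of the two hands are mirror images too

- time, not beyond 15 d, at which the flask holds most left-handed product
- the amount of left-handed product, in percent of the left-handed substrate and right-handed substrate together charged, at that time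

I take the pooled value, 74.4%, for the flask. Following one substrate molecule, I define the exposure as ln(1/surviving fraction) per molar of partner charged:

exposure = 0.284 M⁻¹

I enter the whole 1.04 M of the flask's partner in my ledger, assuming that each substrate molecule taken uses one partner and that the level readings mark the end of free partner:

into product, both hands: 0.133 M
gone some way the readings do not show: 0.907 M

On that assumption partner is the limiting reagent, although its charge exceeds that of both substrates together. By this estimate, left-handed product in the flask should stay below the fraction taken, 25.6%.

The forecast gives 0.15 d (0.04 d to 0.45 d) and 22.5% (20.5% to 26%), reasoning that “The peak therefore comes at or just before the first reading”.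

The flask holds most left-handed product at 0.239 d, later than the forecast's time, and the amount is 21.4%.

    left-handed substrate ⇌ right-handed substrate (k = 0.0920 h⁻¹)
    partner + right-handed substrate → right-handed product (k = 0.00450 M⁻¹ h⁻¹)
    partner ⇌ dormant form (K = 0.260, k = 0.0500 h⁻¹)
    partner + left-handed substrate → left-handed product (k = 0.460 M⁻¹ h⁻¹)
    left-handed product ⇌ right-handed product (k = 0.0130 h⁻¹)
    partner → decomposed reagent (k = 0.690 h⁻¹)

At the start, partner turns into decomposed reagent 5.8 times as fast as it joins left-handed substrate. At 15.0 d the flask holds 0.916 M of decomposed reagent, with partner at 0% and dormant form at 0 M, close to my unread entry of 0.907 M. The flask keeps 76% of its right-handed substrate against my 74.4%. With 2.6 M of partner, the exposure gives 47.8% surviving, and that neighbour flask keeps 56% of its right-handed substrate.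

The earlier runs and the new flask were generated by integration with made-up constants.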